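The route rests on cutting the C3(HBr)–C4(Me2) bond of the bromocyclohexane (ring A). The feature exploited is the quaternary gem-dimethyl carbon C4 next to the ring-fusion methine C5. It is read as a masked isopropenyl group, so C5 and its side chain come from (R)-carvone. In the key step an iron hydride delivers a hydrogen atom to the isopropenyl CH2, and the tertiary C4 radical closes ring A 6-exo onto a tethered C3 aldehyde. One operation creates the second methyl group, the quaternary carbon, the trans-fused bicycle and the C3 oxygen handle for bromide. The precursor is 6-methyl-6-(3-oxopropyl)carvone. Baeyer–Villiger oxygen insertion later turns the carvone ring into the oxepane (ring B).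

Key step: step 4

Remark on numbering:
- Ring A is C1–C2–C3(Br)–C4(Me2)–C5(H)–C10(Me,O).
- Ring B is C5–C6–C7(OH)–C8(=CH2)–C9(CH2Br)–O–C10.
- Carvone C1, C2, C3, C4, C5 and C6 become C9, C8, C7, C6, C5 and C10.
- The isopropenyl carbon becomes C4, and the allyl carbons become C1, C2 and C3.
- The α face is the face of H-5. The β face is the face of the C10 methyl group.

Assumption: the epimers at the one open centre of 3 (C10) and of 7 and 8 (C3) are carried on together. That centre is planarised again in steps 2 and 6, so the SMILES of 3, 7 and 8 leave it open.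

Step 1
Reactants: 1 (R)-(−)-carvone
Product: 3 (5R)-2,6-dimethyl-5-(prop-1-en-2-yl)cyclohex-2-en-1-one (6-methylcarvone), via lithium dienolate 2 (not isolated)
Conditions: LiN(iPr)2, THF, −78 °C; MeI, −78 → 0 °C
Reagents that add atoms: iodomethane, CI; LiN(iPr)2, [Li]N(C(C)C)C(C)C (lithium retained only in 2)
Why: Kinetic deprotonation at the only alpha-prime position gives the cross-conjugated dienolate, whose C-methylation (enolate alkylation) is regiospecific; the new centre forms as an epimer mixture that is erased in step 2.

Step 2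
Reactants: 3 6-methylcarvone
Product: 5 (5S,6S)-6-allyl-2,6-dimethyl-5-(prop-1-en-2-yl)cyclohex-2-en-1-one, via lithium dienolate 4 (not isolated)
Conditions: LiN(iPr)2, THF, −78 → 0 °C; allyl bromide, DMPU, −78 °C → rt
Reagents that add atoms: allyl bromide, C=CCBr; LiN(iPr)2, [Li]N(C(C)C)C(C)C (lithium retained only in 4)
Why: Enolate alkylation of the tetrasubstituted dienolate takes place on the face anti to the adjacent isopropenyl group, which sets quaternary C10 with the allyl group trans and the methyl group cis to the isopropenyl group.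

Step 3
Reactants: 5 6-allyl-6-methylcarvone
Product: 6 3-[(1S,6S)-1,3-dimethyl-2-oxo-6-(prop-1-en-2-yl)cyclohex-3-en-1-yl]propanal
Conditions: PdCl2(PhCN)2 (cat.), CuCl2·2H2O (cat.), AgNO2 (cat.), O2 (1 atm), t-BuOH/MeNO2, rt
Reagents that add atoms: dioxygen, O=O
Why: The nitrite-modified, aldehyde-selective Wacker-type oxidation attacks only the monosubstituted alkene, and the nearby quaternary carbon reinforces anti-Markovnikov oxygen delivery, while the 1,1-disubstituted isopropenyl and the enone alkenes are inert.

Step 4
Reactants: 6 keto aldehyde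
Product: 7 (4aS,8aS)-6-hydroxy-2,5,5,8a-tetramethyl-4a,5,6,7,8,8a-hexahydronaphthalen-1(4H)-one (trans-fused hydroxy enone, both C3 carbinol epimers)
Conditions: Fe(acac)3 (cat.), PhSiH3, EtOH, 60 °C, degassed
Reagents that add atoms: none
Why: Metal-hydride hydrogen atom transfer from an iron hydride, formed from Fe(acac)3 and PhSiH3, to the CH2 terminus of the isopropenyl group gives the tertiary C4 radical, which adds to the carbonyl carbon C3, and the alkoxyl radical is then reduced and protonated by the divalent iron/EtOH couple, which pulls the reversible addition forward. The closest known reaction type is the iron-catalysed reductive radical cyclisation of alkene-tethered carbonyl compounds. Ring A closes in the 6-exo-trig mode through a chair in which the C5 and C10 tether arms are diequatorial on the carvone ring, so the trans ring fusion follows from the centres fixed in step 2. The only new stereocentre is the C3 carbinol, for which the chair should favour equatorial oxygen, but its configuration is of no consequence because C3 becomes a ketone in step 6. The step needs chemoselective, Markovnikov hydrogen atom transfer to one of two alkenes, and the electron-rich 1,1-disubstituted alkene is far more reactive than the electron-poor trisubstituted enone alkene and gives only the tertiary radical. Attack of the C4 radical on the enone is geometrically excluded, since it would need a 4-exo or 5-endo closure.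

Step 5
Reactants: 7 hydroxy enone
Product: 8 (5aS,9aS)-7-hydroxy-3,6,6,9a-tetramethyl-5a,6,7,8,9,9a-hexahydro-1-benzoxepin-2(5H)-one (unsaturated seven-membered lactone, both C3 epimers)
Conditions: mCPBA, CH2Cl2, rt
Reagents that add atoms: mCPBA, O=C(OO)c1cccc(Cl)c1
Why: Baeyer–Villiger oxidation, in whose Criegee adduct the fully substituted C10 migrates in preference to the sp2 carbon C8 and with retention, inserts the ring oxygen between C9 and C10 and fixes the tertiary ether centre, while the electron-poor alkene resists the peracid.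

Step 6
Reactants: 8 hydroxy lactone
Product: 9 (5aS,9aS)-3,6,6,9a-tetramethyl-5,5a,6,8,9,9a-hexahydro-1-benzoxepine-2,7-dione (keto lactone)
Conditions: Dess–Martin periodinane, CH2Cl2, rt
Reagents that add atoms: none
Why: Dess–Martin oxidation converges both C3 carbinol epimers on one ketone under neutral conditions that leave the unsaturated lactone untouched.

Step 7
Reactants: 9 keto lactone
Product: 10 (5aS,7R,9aS)-7-hydroxy-3,6,6,9a-tetramethyl-5a,6,7,8,9,9a-hexahydro-1-benzoxepin-2(5H)-one (axial 3α-alcohol)
Conditions: LiBH(s-Bu)3, THF, −78 °C; then H2O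
Reagents that add atoms: none
Why: In this diastereoselective ketone reduction the bulky trialkylborohydride attacks the 4,4-dimethyl ketone along the equatorial trajectory and gives the axial 3α-alcohol, while the alpha-methyl, beta-substituted unsaturated lactone is too poor an acceptor to be reduced at −78 °C.

Step 8
Reactants: 10 3α-hydroxy lactone
Product: 11 (5aS,7R,9aS)-3,6,6,9a-tetramethyl-2-methylidene-2,5,5a,6,7,8,9,9a-octahydro-1-benzoxepin-7-ol (dienol ether)
Conditions: Cp2TiMe2 (excess), toluene, 75 °C, dark
Reagents that add atoms: Cp2TiMe2, [CH3-].[CH3-].[CH-]1C=CC=C1.[CH-]1C=CC=C1.[Ti+4]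
Why: Petasis methylenation via Cp2Ti=CH2 converts the lactone carbonyl into the exocyclic enol ether without enolisation, and the hindered free alcohol only consumes extra reagent and is released on work-up.

Step 9
Reactants: 11 dienol ether
Product: 13 (2R,5aS,7R,9aS)-2-(hydroxymethyl)-3,6,6,9a-tetramethyl-2,5,5a,6,7,8,9,9a-octahydro-1-benzoxepin-7-ol (diol), via bis-boryl adduct 12 (not isolated)
Conditions: 9-BBN-H, THF, 0 °C → rt; then NaOH, H2O2, 0 °C
Reagents that add atoms: 9-BBN-H, B1C2CCCC1CCC2 (boron retained only in 12); hydrogen peroxide, OO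
Why: In this hydroboration–oxidation 9-BBN-H adds to the electron-rich 1,1-disubstituted enol ether alkene with boron on the terminal carbon and ignores the trisubstituted alkene, and approach from the α face, anti to the β-methyl group on C10 across the ring oxygen, puts H-9 α and the CH2OH group β.

Step 10
Reactants: 13 diol
Product: 14 (2R,5aS,7S,9aS)-7-bromo-2-(bromomethyl)-3,6,6,9a-tetramethyl-2,5,5a,6,7,8,9,9a-octahydro-1-benzoxepine (dibromo oxepene)
Conditions: CBr4, PPh3, toluene, 0 → 80 °C
Reagents that add atoms: tetrabromomethane, BrC(Br)(Br)Br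
Why: In this double Appel reaction the primary alcohol reacts in the cold and the axial oxyphosphonium group at the neopentyl-type C3 is displaced on heating by bromide from the equatorial side with inversion (SN2), which gives the equatorial 3β-bromide.

Step 11
Reactants: 14 dibromo oxepene
Product: 15 7α,8α-epoxide of 14
Conditions: mCPBA, CH2Cl2, 0 °C
Reagents that add atoms: mCPBA, O=C(OO)c1cccc(Cl)c1
Why: Prilezhaev epoxidation of the only alkene should occur from the α face, because the β face is screened by the C9 bromomethyl and C10 methyl groups, and this sets the C7–O configuration.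

Step 12
Reactants: 15 epoxy dibromide
Product: 16 (2R,4R,5aS,7S,9aS)-7-bromo-2-(bromomethyl)-6,6,9a-trimethyl-3-methylidenedecahydro-1-benzoxepin-4-ol (target)
Conditions: Cp2TiCl2, Mn, THF, rt (green Cp2TiCl solution preformed and decanted from Mn before addition of 15); then 1 M HCl
Reagents that add atoms: none
Why: In this radical epoxide-to-allylic-alcohol isomerisation trivalent titanium opens the epoxide homolytically to the tertiary C8 radical with the titanium alkoxide on C7, and a second Cp2TiCl removes the most accessible beta-hydrogen, that of the methyl group, which gives the exocyclic methylene with C7–O untouched under neutral conditions that spare both unactivated alkyl bromides.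

Compound list
1 | (R)-(−)-carvone | CC1=CC[C@H](CC1=O)C(C)=C | starting material
2 | lithium cross-conjugated dienolate of 1 | CC1=CC[C@@H](C(C)=C)C=C1O[Li] | intermediate
3 | (5R)-2,6-dimethyl-5-(prop-1-en-2-yl)cyclohex-2-en-1-one, C6 epimers | CC1=CC[C@@H](C(C)=C)C(C)C1=O | intermediate
4 | lithium cross-conjugated dienolate of 3 | CC1=CC[C@@H](C(C)=C)C(C)=C1O[Li] | intermediate
5 | (5S,6S)-6-allyl-2,6-dimethyl-5-(prop-1-en-2-yl)cyclohex-2-en-1-one | CC1=CC[C@@H](C(C)=C)[C@](C)(CC=C)C1=O | intermediate
6 | 3-[(1S,6S)-1,3-dimethyl-2-oxo-6-(prop-1-en-2-yl)cyclohex-3-en-1-yl]propanal | CC1=CC[C@@H](C(C)=C)[C@](C)(CCC=O)C1=O | intermediate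
7 | (4aS,8aS)-6-hydroxy-2,5,5,8a-tetramethyl-4a,5,6,7,8,8a-hexahydronaphthalen-1(4H)-one, C3 carbinol epimers | CC1=CC[C@H]2C(C)(C)C(O)CC[C@]2(C)C1=O | intermediate
8 | (5aS,9aS)-7-hydroxy-3,6,6,9a-tetramethyl-5a,6,7,8,9,9a-hexahydro-1-benzoxepin-2(5H)-one, C3 carbinol epimers | CC1=CC[C@H]2C(C)(C)C(O)CC[C@]2(C)OC1=O | intermediate
9 | (5aS,9aS)-3,6,6,9a-tetramethyl-5,5a,6,8,9,9a-hexahydro-1-benzoxepine-2,7-dione | CC1=CC[C@H]2C(C)(C)C(=O)CC[C@]2(C)OC1=O | intermediate
10 | (5aS,7R,9aS)-7-hydroxy-3,6,6,9a-tetramethyl-5a,6,7,8,9,9a-hexahydro-1-benzoxepin-2(5H)-one (axial 3α-OH) | CC1=CC[C@H]2C(C)(C)[C@H](O)CC[C@]2(C)OC1=O | intermediate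
11 | (5aS,7R,9aS)-3,6,6,9a-tetramethyl-2-methylidene-2,5,5a,6,7,8,9,9a-octahydro-1-benzoxepin-7-ol | CC1=CC[C@H]2C(C)(C)[C@H](O)CC[C@]2(C)OC1=C | intermediate
12 | bis-boryl adduct of 11 (B-alkyl-9-BBN at the C9 methylene carbon, O-boryl at C3) | CC1=CC[C@H]2C(C)(C)[C@H](OB3C4CCCC3CCC4)CC[C@]2(C)O[C@H]1CB5C6CCCC5CCC6 | intermediate
13 | (2R,5aS,7R,9aS)-2-(hydroxymethyl)-3,6,6,9a-tetramethyl-2,5,5a,6,7,8,9,9a-octahydro-1-benzoxepin-7-ol | CC1=CC[C@H]2C(C)(C)[C@H](O)CC[C@]2(C)O[C@H]1CO | intermediate
14 | (2R,5aS,7S,9aS)-7-bromo-2-(bromomethyl)-3,6,6,9a-tetramethyl-2,5,5a,6,7,8,9,9a-octahydro-1-benzoxepine | CC1=CC[C@H]2C(C)(C)[C@@H](Br)CC[C@]2(C)O[C@H]1CBr | intermediate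
15 | 7α,8α-epoxide of 14 | C[C@@]12O[C@@H]1C[C@H]3C(C)(C)[C@@H](Br)CC[C@]3(C)O[C@H]2CBr | intermediate
16 | (2R,4R,5aS,7S,9aS)-7-bromo-2-(bromomethyl)-6,6,9a-trimethyl-3-methylidenedecahydro-1-benzoxepin-4-ol | C=C1[C@H](O)C[C@H]2C(C)(C)[C@@H](Br)CC[C@]2(C)O[C@H]1CBr | target

Total step count: 12
Longest linear sequence: 12 steps, from 1

Steps most likely to fail

**Step 4 (key step).** Beta-scission of the cyclised alkoxyl radical back to the tertiary C4 radical may outrun its reduction. Plain hydrogenation of the isopropenyl group, or silane reduction of the aldehyde, would then take over.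

The fallback keeps the same ring closure but uses an irreversible acceptor, and it sets out from 6:
- Treatment of 6 with I2 and aqueous NH3 in THF should give the nitrile F1.
- Under Fe(acac)3, PhSiH3 and EtOH the same tertiary radical adds 6-exo-dig to the nitrile carbon.
- The iminyl radical is reduced to the N–H ketimine F2, which hydrolyses on work-up to the enedione F3.
- NaBH4 in MeOH/CH2Cl2 at −78 °C reduces the saturated C3 ketone in preference to the conjugated one, and the route is rejoined at 7.

**Step 10.** Loss of the axial oxyphosphonium group at the neopentyl-type C3 may outrun SN2 displacement. The competing paths are elimination towards C2 and a 1,2-methyl shift from C4.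

The fallback replaces substitution by a radical hydrogenation, and it sets out from 13:
- One equivalent of CBr4/PPh3 at 0 °C converts only the primary alcohol and gives the bromo alcohol F4.
- Dess–Martin oxidation gives the bromo ketone F5.
- Preformed (PhO)3P·Br2 with Et3N gives the ring A vinyl bromide F6.
- mCPBA epoxidises only the electron-rich C7=C8 alkene, from the α face, to the epoxy vinyl bromide F7.
- Hydrogen atom transfer hydrogenation with Mn(dpm)3 (cat.), PhSiH3 and t-BuOOH in i-PrOH saturates the vinyl bromide without loss of bromine.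
- The alpha-bromo radical at C3 takes up hydrogen from the open α face, which leaves bromine equatorial, and the route is rejoined at 15.

**Step 5.** Peracid addition to the hindered, conjugated C9 ketone may be so slow that alkene epoxidation competes or no reaction occurs.

The fallback masks the enone as a saturated ketone, and it sets out from 7:
- PhSH with Et3N adds to C7 and gives the beta-phenylthio ketone F8. Its new centres at C7 and C8 are of no consequence.
- Excess mCPBA oxidises sulfur to the sulfone and carries out the now easier Baeyer–Villiger insertion with migration of C10. This gives the beta-sulfonyl lactone F9.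
- DBU expels sulfinate by E1cB elimination and restores the C7=C8 alkene, and the route is rejoined at 8.

Further compounds
F1 | step 4 | 3-[(1S,6S)-1,3-dimethyl-2-oxo-6-(prop-1-en-2-yl)cyclohex-3-en-1-yl]propanenitrile | CC1=CC[C@@H](C(C)=C)[C@](C)(CCC#N)C1=O
F2 | step 4 | (4aS,8aS)-6-imino-2,5,5,8a-tetramethyl-4a,5,6,7,8,8a-hexahydronaphthalen-1(4H)-one (N–H ketimine) | CC1=CC[C@H]2C(C)(C)C(=N)CC[C@]2(C)C1=O
F3 | step 4 | (4aS,8aS)-2,5,5,8a-tetramethyl-4,4a,5,7,8,8a-hexahydronaphthalene-1,6-dione (enedione) | CC1=CC[C@H]2C(C)(C)C(=O)CC[C@]2(C)C1=O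
F4 | step 10 | (2R,5aS,7R,9aS)-2-(bromomethyl)-3,6,6,9a-tetramethyl-2,5,5a,6,7,8,9,9a-octahydro-1-benzoxepin-7-ol | CC1=CC[C@H]2C(C)(C)[C@H](O)CC[C@]2(C)O[C@H]1CBr
F5 | step 10 | (2R,5aS,9aS)-2-(bromomethyl)-3,6,6,9a-tetramethyl-5,5a,6,8,9,9a-hexahydro-1-benzoxepin-7(2H)-one | CC1=CC[C@H]2C(C)(C)C(=O)CC[C@]2(C)O[C@H]1CBr
F6 | step 10 | (2R,5aS,9aS)-7-bromo-2-(bromomethyl)-3,6,6,9a-tetramethyl-2,5,5a,6,9,9a-hexahydro-1-benzoxepine (C2=C3 vinyl bromide) | CC1=CC[C@H]2C(C)(C)C(Br)=CC[C@]2(C)O[C@H]1CBr
F7 | step 10 | 7α,8α-epoxide of F6 | C[C@@]12O[C@@H]1C[C@H]3C(C)(C)C(Br)=CC[C@]3(C)O[C@H]2CBr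
F8 | step 5 | C7 phenylthio adduct of 7 (C7, C8 and C3 open) | CC1C(Sc3ccccc3)C[C@H]2C(C)(C)C(O)CC[C@]2(C)C1=O
F9 | step 5 | C7 phenylsulfonyl saturated lactone (C7, C8 and C3 open) | CC1C(S(=O)(=O)c3ccccc3)C[C@H]2C(C)(C)C(O)CC[C@]2(C)OC1=O
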